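# Total synthesis of robustol by macrolactonisation, titanium-mediated ester–olefin ring closure and late aromatisation of ring A

Locants used throughout:
- The chain carbons are C1–C14.
- The ring A carbons are C1'–C6', with OH on C1', chain carbon C14 on C3' and the ether oxygen on C5'.
- The ring B carbons are C1''–C6'', with the ether oxygen on C1'', OH on C2'' and C6'', and chain carbon C1 on C4''.
- TBS = tert-butyldimethylsilyl. MNBA = 2-methyl-6-nitrobenzoic anhydride.

## Analysis of the target

Robustol (23) is a 22-membered meta,para-cyclophane. Its two benzene rings are joined twice, once by a diaryl ether oxygen and once by an unbranched chain of fourteen methylene groups. Ring A is 1,3,5-trisubstituted, and ring B is a 2-aryloxyresorcinol that carries the chain para to the ether oxygen. There is no stereocentre, and the large ring lets both arenes rotate, so the target is achiral and every sp3 centre made on the way is temporary. Free ring B is electron-rich and sensitive to oxidants, so its two hydroxyls are best carried as methyl ethers to the last step; the saturated chain offers no handle but tolerates almost everything.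

The hard bond is O–C5'. Its oxygen lies between two ortho oxygen substituents and is a hindered partner in any arylation, ring A carries only meta donor groups and cannot support nucleophilic aromatic substitution, and closing the ring at this bond would add the entropic cost of a 22-membered ring. The strategy rests on one observation: C1''–O–C5' would be an ordinary aryl ester if C5' were a carboxyl carbon, and ring A could then be laid out as the open chain C5'(=O)–C4'H2–C3'H(chain)–C2'H2–C1'H(OTBS)–C6'H=CH2. The ester is closed as a macrolactone and C5' is then joined to C6' with loss of the carbonyl oxygen, so the ester oxygen becomes the ether oxygen without ever being displaced, and ring A reaches the aromatic level by oxidation-state changes alone.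

## Retrosynthetic reasoning

**23 ⇒ 22 (two O–CH3 bonds).** The ring B hydroxyls are masked as methyl ethers, which leads back to the dimethyl ether 22. These bonds are cut last because the free 2-aryloxyresorcinol would not survive the organometallic and oxidative steps. The forward reaction must cleave two sp3 C–O bonds and leave the diaryl ether, which has none, untouched.

**22 ⇒ 21 ⇒ 20 (the hydrogens on C2' and C3').** Phenol 22 is the enol form of the cross-conjugated dienone 21. Dienone 21 differs from the macrocyclic 3-aryloxycyclohexenone 20 only by two hydrogens. Lowering ring A to this level changes C5' from an arene carbon into the β-carbon of a vinylogous ester. The forward step is a dehydrogenation driven by aromatisation, and it also removes the C3' stereocentre.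

**20 ⇒ 19 ⇒ 18 (oxidation level and protection at C1').** The carbonyl of 20 comes from the allylic alcohol 19, which comes from its silyl ether 18. C1' must be at the protected carbinol level during the key step, because a ketone there would compete with the ester for the titanium reagent. The forward steps must avoid acid, since 19 is a 3-aryloxy allylic alcohol.

**18 ⇒ 17 ⇒ 16 (the C5'=C6' bond, key disconnection).** Cutting the enol ether double bond, returning an oxygen to C5' and a methylene to C6', gives the aryl macrolactone 16. This is the only ring A bond whose removal changes the O–C5' linkage from an ether into an ester. Every other cut leaves the ether problem in place. What is gained is that the hindered C–O bond becomes an acylation. The forward reaction must put a titanium alkylidene on C6' (17) and have it olefinate the ester carbonyl five atoms away.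

**16 ⇒ 15 ⇒ 14 (the acyl C5'–O bond).** The macrolactone opens to the seco acid 14, which is activated in the flask as the mixed anhydride 15. Acylation of a phenol is fast and irreversible, and it is served by the largest set of macrocyclisation methods available. The C1' oxygen must already be silylated, because a free hydroxyl in the δ-position would attack the aryl ester and contract the ring to a six-membered lactone.

**14 ⇒ 13 ⇒ 12 ⇒ 11 + 10 (the C14–C3' bond).** Acid 14 comes from the methyl ester 13. C3' of 13 is β to the ester, so it is the natural site of a conjugate addition. The chain Grignard reagent 11 (from bromide 6) adds to the dienoate 10, with the silyl ketene acetal 12 as the trapped enolate. This cut divides the seco acid into two fragments of similar size and brings in all six ring A carbons, with C1' already silylated. It avoids a symmetric diacid precursor, whose two equal arms would have to be differentiated and adjusted in oxidation level over several steps. It also avoids a δ-hydroxy ester stage that would lactonise.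

**10 ⇒ 8 + 9, 8 ⇒ 7 (the C3'=C4' bond).** The enoate double bond of 10 is a cross-metathesis bond between the silyl ether 8 and methyl acrylate 9. Compound 8 is the silyl ether of the commercial dienol 7. The forward reaction must engage the unhindered allyl terminus of 8 and spare the vinyl group next to the silyloxy carbon, which is needed in the key step.

**6 ⇒ 5 + 2, 5 ⇐ 4 ⇐ 3, 2 ⇐ 1 (the C4''–C1 bond).** The aryl–alkyl bond is cut to the aryl Grignard reagent 5 and the symmetric dibromide 2. Reagent 5 comes from bromophenol 3 through its silyl ether 4, and 2 comes from diol 1. Cutting here leaves exactly fourteen chain carbons in one cheap building block. It creates no alkene, so no hydrogenation is needed and no protecting group is chosen that would later clash with the vinyl group. The aryl silyl ether is removed in the same pot as the methyl ester.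

## Alternatives that were turned down

**Alternative 1:** The disconnection removes ring B altogether. C4''–C5'' and C2''–C3'' are cut, which leads to the 4-chlorocyclobutenone A1.
- **Structure of A1.** Its four-membered ring, derived from squaric acid chemistry, carries the ring A aryloxy group next to the carbonyl, a methoxy group on the other alkene carbon and chlorine on the sp3 carbon. The C14 chain on ring A ends in a 1-(tributylstannyl)vinyl group.
- **Forward key step.** An intramolecular Stille coupling would replace chlorine by the vinyl carbon, forming C4''–C5'' and the 22-membered ring. The 4-alkenylcyclobutenone would then open in a conrotatory 4π process to a dienylketene, close in a 6π process (C2''–C3'') and tautomerise to phenol A2. A2 is robustol with the ring A hydroxyl and one ring B hydroxyl methylated.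
- **In its favour.** The crowded O–C1'' bond comes from addition–elimination on an electrophilic four-membered ring and not from an arylation. Aromatisation drives the cascade and needs no separate oxidation. Arene and macrocycle appear in one operation.
- **Against it.** The macrocyclisation depends on transmetalation of an α-substituted vinylstannane, which is slow. At the dilution a 22-membered ring demands, protodestannylation, cine substitution and decay of the heat- and base-sensitive chloride have time to compete.
- **Cost of A1.** Two different oxygen substituents must be placed regioselectively, the correct carbonyl must be reduced and chlorinated, and the internal stannane needs a regiocontrolled hydrostannation. Tin is used in stoichiometric amount.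
- **Comparison.** Both plans build one arene late and both avoid a diaryl ether coupling. Alternative 1 is stronger in ending directly at the aromatic level, whereas the chosen route spends four steps after its key step. In exchange, the chosen route closes the macrocycle by a plain acylation and forms its key carbon–carbon bond in a six-membered ring, so the two difficult events are never superimposed.

**Alternative 2:** Ring A is again carried at the cyclohexenone level, but the bond cut is O–C5' itself.
- **Disconnection.** The macrocyclic enone A4, identical with compound 20 of the chosen route, is traced to the seco compound A3. A3 is a 3-chlorocyclohex-2-enone whose C5 bears the tetradecyl chain, which ends in the free 4-hydroxy-3,5-dimethoxyphenyl group.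
- **Forward key step.** Base would generate the phenoxide. It adds to the β-carbon of the chloroenone and expels chloride, a vinylogous acyl substitution that closes the 22-membered ring.
- **In its favour.** The six-membered ring comes from classical diketone chemistry. No titanium reagent and no silyl groups are needed. The product already has the right oxidation level, so only dehydrogenation and demethylation remain. On step economy and on the maturity of each single reaction this plan is stronger than the chosen one.
- **Against it.** The ring-closing event is still the attack of the di-ortho-substituted phenoxide on carbon, now on an electrophile less reactive than an activated acyl group. The chloroenone has acidic α'- and γ-hydrogens, so long reaction times under basic, dilute conditions invite deprotonation, self-condensation and hydrolysis by traces of water. Aryloxide addition–elimination is also reversible, so oligomers and ring can interconvert, and few means exist to force the closure.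
- **Comparison.** The chosen strategy offers the best-developed macrocyclisation, makes O–C5' as an acyl–oxygen bond and meets the same enone 20. Alternative 2 therefore remains a reserve entry to the late intermediates.

**Alternative 3:** The chain is cut at its ring B end.
- **Disconnection.** The C1=C2 alkene of macrocycle A6 is traced to the 23-membered benzylic sulfone A5. In A5, C1 and C2 are bridged by SO2, and both arenes and the diaryl ether are already present.
- **Forward key step.** In situ α-halogenation and base would give an episulfone. It loses SO2 and contracts the ring to A6 (either alkene geometry serves). Hydrogenation and threefold demethylation follow.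
- **In its favour.** The ring closure that precedes A5 uses a soft, unhindered sulfur nucleophile on a benzylic electrophile, one of the most forgiving macrocyclisations. The Ramberg–Bäcklund contraction is intramolecular and works well for benzylic sulfones. Both arenes are bought, so ring A needs no redox chemistry. Its ring-forming steps carry less risk than those of the chosen route.
- **Against it.** The real problem is untouched. The hindered diaryl ether must still be made by an intermolecular copper-mediated coupling of a 2,6-dioxygenated phenol with an unactivated meta-substituted aryl halide, which is the least favourable pairing for such couplings. Sulfur is introduced, oxidised and expelled, and the alkene is then hydrogenated; those steps add no atom to the target. Ring A also needs an ω-functionalised thirteen-carbon chain.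
- **Comparison.** In step count it is equal or longer. The chosen strategy instead creates the C1''–O–C5' linkage without any arylation.

Key step: step 9

Assumption: robustol has no stereocentre and no hindered rotation in its 22-membered ring, so racemic 7 and diastereomer mixtures are carried throughout, and 3 is taken to be a catalogue compound.

## Route

Step 1
Reactants: 1 tetradecane-1,14-diol
Product: 2 1,14-dibromotetradecane
Conditions: 48% aq HBr (excess), conc. H2SO4, reflux
Reagents that add atoms: hydrogen bromide, Br
Why: Acid-promoted SN2 substitution of both primary hydroxyl groups by bromide; the symmetric diol has no other reactive site, and exhaustive reaction removes any selectivity question.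

Step 2
Reactants: 3 4-bromo-2,6-dimethoxyphenol
Product: 4 (4-bromo-2,6-dimethoxyphenoxy)(tert-butyl)dimethylsilane
Conditions: TBSCl, imidazole, DMF, rt
Reagents that add atoms: tert-butyldimethylsilyl chloride, CC(C)(C)[Si](C)(C)Cl
Why: Imidazole-promoted silylation of a phenol; the aryl silyl ether withstands magnesium insertion and organocopper chemistry and can later be removed by hydroxide, because a phenoxide leaves silicon far more easily than an alkoxide.

Step 3
Reactants: 4 (4-bromo-2,6-dimethoxyphenoxy)(tert-butyl)dimethylsilane; 2 1,14-dibromotetradecane (3 equiv)
Product: 6 [4-(14-bromotetradecyl)-2,6-dimethoxyphenoxy](tert-butyl)dimethylsilane, via arylmagnesium bromide 5 (not isolated)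
Conditions: Mg turnings (I2), THF, reflux; then slow addition to 2, Li2CuCl4 (3 mol%), THF, 0 °C to rt
Reagents that add atoms: none
Why: Grignard formation followed by a Kochi-type copper-catalysed sp2–sp3 cross-coupling with a primary alkyl bromide forms C4''–C1. Slow addition of 5 to an excess of the symmetric dibromide should keep double arylation minor, and unreacted 2 is much less polar than 6 and can be recovered.

Step 4
Reactants: 7 hexa-1,5-dien-3-ol (racemic)
Product: 8 tert-butyl(hexa-1,5-dien-3-yloxy)dimethylsilane (racemic)
Conditions: TBSCl, imidazole, CH2Cl2, rt
Reagents that add atoms: tert-butyldimethylsilyl chloride, CC(C)(C)[Si](C)(C)Cl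
Why: Standard silylation of a secondary allylic alcohol. The group is placed this early because a free C1' hydroxyl would later attack the aryl ester, and because its bulk differentiates the two alkenes in step 5; the stereocentre (future C1') is racemic and is erased in step 11.

Step 5
Reactants: 8 tert-butyl(hexa-1,5-dien-3-yloxy)dimethylsilane; 9 methyl acrylate (3 equiv)
Product: 10 methyl (2E)-5-[(tert-butyldimethylsilyl)oxy]hepta-2,6-dienoate (racemic)
Conditions: second-generation Hoveyda–Grubbs catalyst RuCl2(H2IMes)(=CH-C6H4-2-OiPr) (2 mol%), CH2Cl2, 40 °C
Reagents that add atoms: none
Why: Olefin cross-metathesis between a fast-reacting unhindered allyl terminus and an electron-poor acrylate that dimerises slowly; the vinyl group next to the bulky silyloxy carbon reacts much more slowly and should be spared if the reaction is stopped once 8 is consumed. The E-enoate is the thermodynamic product, and ring closure of the 1,5-diene is impossible because it would give a cyclobutene.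

Step 6
Reactants: 6 [4-(14-bromotetradecyl)-2,6-dimethoxyphenoxy](tert-butyl)dimethylsilane; 10 methyl (2E)-5-[(tert-butyldimethylsilyl)oxy]hepta-2,6-dienoate
Product: 13 methyl 3-{2-[(tert-butyldimethylsilyl)oxy]but-3-en-1-yl}-17-{4-[(tert-butyldimethylsilyl)oxy]-3,5-dimethoxyphenyl}heptadecanoate (diastereomer mixture), via alkylmagnesium bromide 11 (not isolated), via silyl ketene acetal 12 (not isolated)
Conditions: Mg turnings (I2), THF, 45 °C; then CuBr·SMe2 (15 mol%), TMSCl (2 equiv), 10, THF, −78 to −30 °C; aq NH4Cl
Reagents that add atoms: none
Why: Copper-catalysed, chlorosilane-accelerated 1,4-addition of a primary alkyl Grignard reagent to an E-enoate forms C14–C3'; TMSCl traps the enolate as 12, which suppresses 1,2-addition and is hydrolysed on work-up. The allylic silyl ether is too poor a leaving group for allylic substitution. The new stereocentre C3' is formed without control relative to C1', which is harmless because both centres become sp2 in steps 11 and 12.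

Step 7
Reactants: 13 methyl 3-{2-[(tert-butyldimethylsilyl)oxy]but-3-en-1-yl}-17-{4-[(tert-butyldimethylsilyl)oxy]-3,5-dimethoxyphenyl}heptadecanoate
Product: 14 3-{2-[(tert-butyldimethylsilyl)oxy]but-3-en-1-yl}-17-(4-hydroxy-3,5-dimethoxyphenyl)heptadecanoic acid (diastereomer mixture)
Conditions: LiOH·H2O (6 equiv), THF/MeOH/H2O, 40 °C; then cold 0.5 M HCl to pH 4
Reagents that add atoms: lithium hydroxide, [Li+].[OH-]
Why: Saponification of the methyl ester by acyl–oxygen cleavage, with hydroxide attack on the silicon of the aryl silyl ether in the same pot. The secondary alkyl TBS ether is stable to aqueous base, and the mild cold acidification should leave it in place, so no δ-lactone can form.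

Step 8
Reactants: 14 3-{2-[(tert-butyldimethylsilyl)oxy]but-3-en-1-yl}-17-(4-hydroxy-3,5-dimethoxyphenyl)heptadecanoic acid
Product: 16 22-membered aryl macrolactone of 14 (carboxyl carbon C5' esterified by the C1'' oxygen; 2-(TBS-oxy)but-3-enyl side chain on C3'; diastereomer mixture), via mixed anhydride 15 (not isolated)
Conditions: MNBA (1.5 equiv), DMAP (4 equiv), CH2Cl2, syringe-pump addition of 14 to a final 1 mM, rt to 40 °C
Reagents that add atoms: none
Why: Shiina macrolactonisation: MNBA converts the acid into 15, DMAP selects the unhindered aliphatic acyl group, and the acylpyridinium ion is captured by the phenol. The 22-membered ring is strain-free, so only entropy has to be paid, by high dilution. Acylation of a 2,6-dimethoxyphenol is ordinary chemistry, and no free hydroxyl is left that could translactonise.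

Step 9
Reactants: 16 22-membered aryl macrolactone
Product: 18 macrocyclic 1-aryloxy-3-(TBS-oxy)-5-alkylcyclohexene (C5'=C6' enol ether; C5' bound through oxygen to C1'' and C3' through the (CH2)14 chain to C4'' of the 2,6-dimethoxyphenyl ring; diastereomer mixture), via titanium alkylidene 17 (not isolated)
Conditions: TiCl4, TMEDA, THF/CH2Cl2, 0 °C; Zn dust, PbCl2 (cat.), rt; then 16 (5 mM), CH3CHBr2, 65 °C; aq K2CO3 quench, basic alumina
Reagents that add atoms: none
Why: Zinc, activated by a trace of PbCl2, turns CH3CHBr2 into a geminal dizinc species that is passed on to TMEDA-ligated low-valent titanium, giving a nucleophilic titanium ethylidene of the Takai–Utimoto type. This alkylidene is expected to exchange with the only alkene of 16 by [2+2] addition and cycloreversion, releasing propene and placing titanium on C6' (17, drawn as its dichloride with TMEDA omitted); the other order, ethylidenation of the ester and then titanium-mediated ring-closing metathesis, would end at the same product. In 17 the Ti=C6' bond adds across the C5'=O bond, and the bicyclic oxatitanacyclobutane cycloreverts to a strong Ti=O bond and the C5'=C6' double bond. The closest known reaction type is the olefinic-ester cyclisation with this same reagent system, which makes cyclic enol ethers; the carbocyclic mode, with the alkene on the acyl side so that the ester oxygen ends up exocyclic, is known from the thioacetal–Cp2Ti[P(OEt)3]2 variant on alkyl esters, and aryl esters are established partners of titanium alkylidenes in plain methylenation. One ring is closed, the six-membered carbocycle C5'–C4'–C3'–C2'–C1'–C6', by intramolecular carbonyl olefination at the C5'–C6' bond, and the 22-membered ring is kept because neither C–O bond of the C5'–O–C1'' bridge is ever broken. No stereocentre is formed, and those at C1' and C3' are untouched and later erased, so both diastereomers serve. The step needs one carbonyl and one alkene to react and needs ring closure to outrun plain ethylidenation: 16 has no other C=O or C=C, the allylic oxygen is blocked as a silyl ether, the aryl ester is more electrophilic than an alkyl ester, and six-membered ring formation is the best kinetic case for the intramolecular path.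

Step 10
Reactants: 18 macrocyclic 1-aryloxy-3-(TBS-oxy)-5-alkylcyclohexene
Product: 19 macrocyclic 3-aryloxy-5-alkylcyclohex-2-en-1-ol (free hydroxyl on C1'; diastereomer mixture)
Conditions: TBAF (1.5 equiv), THF, 0 °C to rt; aq NaHCO3 work-up, base-washed glassware, used crude
Reagents that add atoms: none
Why: Fluoride-induced Si–O cleavage under basic conditions. Acid is excluded throughout because 19 is a 3-aryloxy allylic alcohol that would ionise at C1' and hydrolyse with loss of the ring B phenol.

Step 11
Reactants: 19 macrocyclic 3-aryloxy-5-alkylcyclohex-2-en-1-ol
Product: 20 macrocyclic 3-aryloxy-5-alkylcyclohex-2-en-1-one (racemic; carbonyl at C1')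
Conditions: activated MnO2 (20 equiv), CH2Cl2, rt
Reagents that add atoms: none
Why: Neutral heterogeneous oxidation of an allylic alcohol, which touches neither the enol ether nor the dimethoxyarene. It removes the C1' stereocentre and turns the labile alcohol into a robust vinylogous aryl ester.

Step 12
Reactants: 20 macrocyclic 3-aryloxy-5-alkylcyclohex-2-en-1-one
Product: 22 robustol 2'',6''-di-O-methyl ether, via cross-conjugated dienone 21 (not isolated)
Conditions: Pd(O2CCF3)2 (5 mol%), 2-(dimethylamino)pyridine (10 mol%), TsOH·H2O (20 mol%), O2 (1 atm), DMSO, 80 °C
Reagents that add atoms: none
Why: Aerobic palladium-catalysed dehydrogenation of a cyclohexenone to a phenol: divalent palladium forms the C2' enolate, β-hydride elimination of the C3' hydrogen gives 21, which tautomerises irreversibly to the phenol, and oxygen reoxidises zerovalent palladium. The last stereocentre (C3') disappears, and the 1,3,5-pattern of ring A follows directly from the substitution of 20.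

Step 13
Reactants: 22 robustol 2'',6''-di-O-methyl ether
Product: 23 robustol
Conditions: BBr3 (5 equiv), CH2Cl2, −78 °C to rt; then H2O, 0 °C
Reagents that add atoms: none
Why: Lewis-acid-mediated cleavage of aryl methyl ethers, in which bromide attacks the methyl carbon of the boron-complexed ether. The diaryl ether offers no sp3 carbon for that attack and should survive, and the free ring A phenol only consumes one equivalent of reagent.

## Compound list

1 | tetradecane-1,14-diol | OCCCCCCCCCCCCCCO | starting material
2 | 1,14-dibromotetradecane | BrCCCCCCCCCCCCCCBr | intermediate
3 | 4-bromo-2,6-dimethoxyphenol | COc1cc(Br)cc(OC)c1O | starting material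
4 | (4-bromo-2,6-dimethoxyphenoxy)(tert-butyl)dimethylsilane | COc1cc(Br)cc(OC)c1O[Si](C)(C)C(C)(C)C | intermediate
5 | {4-[(tert-butyldimethylsilyl)oxy]-3,5-dimethoxyphenyl}magnesium bromide (not isolated) | COc1cc([Mg]Br)cc(OC)c1O[Si](C)(C)C(C)(C)C | intermediate
6 | [4-(14-bromotetradecyl)-2,6-dimethoxyphenoxy](tert-butyl)dimethylsilane | COc1cc(CCCCCCCCCCCCCCBr)cc(OC)c1O[Si](C)(C)C(C)(C)C | intermediate
7 | hexa-1,5-dien-3-ol (racemic) | C=CCC(O)C=C | starting material
8 | tert-butyl(hexa-1,5-dien-3-yloxy)dimethylsilane (racemic) | C=CCC(O[Si](C)(C)C(C)(C)C)C=C | intermediate
9 | methyl acrylate | COC(=O)C=C | starting material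
10 | methyl (2E)-5-[(tert-butyldimethylsilyl)oxy]hepta-2,6-dienoate (racemic) | COC(=O)/C=C/CC(O[Si](C)(C)C(C)(C)C)C=C | intermediate
11 | (14-{4-[(tert-butyldimethylsilyl)oxy]-3,5-dimethoxyphenyl}tetradecyl)magnesium bromide (not isolated) | COc1cc(CCCCCCCCCCCCCC[Mg]Br)cc(OC)c1O[Si](C)(C)C(C)(C)C | intermediate
12 | trimethylsilyl ketene acetal of ester 13 (alkene and diastereomer mixture, not isolated) | COC(O[Si](C)(C)C)=CC(CC(O[Si](C)(C)C(C)(C)C)C=C)CCCCCCCCCCCCCCc1cc(OC)c(O[Si](C)(C)C(C)(C)C)c(OC)c1 | intermediate
13 | methyl 3-{2-[(tert-butyldimethylsilyl)oxy]but-3-en-1-yl}-17-{4-[(tert-butyldimethylsilyl)oxy]-3,5-dimethoxyphenyl}heptadecanoate (diastereomer mixture) | COC(=O)CC(CC(O[Si](C)(C)C(C)(C)C)C=C)CCCCCCCCCCCCCCc1cc(OC)c(O[Si](C)(C)C(C)(C)C)c(OC)c1 | intermediate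
14 | 3-{2-[(tert-butyldimethylsilyl)oxy]but-3-en-1-yl}-17-(4-hydroxy-3,5-dimethoxyphenyl)heptadecanoic acid (diastereomer mixture) | OC(=O)CC(CC(O[Si](C)(C)C(C)(C)C)C=C)CCCCCCCCCCCCCCc1cc(OC)c(O)c(OC)c1 | intermediate
15 | mixed anhydride of acid 14 and 2-methyl-6-nitrobenzoic acid (not isolated) | Cc1cccc([N+](=O)[O-])c1C(=O)OC(=O)CC(CC(O[Si](C)(C)C(C)(C)C)C=C)CCCCCCCCCCCCCCc1cc(OC)c(O)c(OC)c1 | intermediate
16 | 22-membered aryl macrolactone with a 2-(TBS-oxy)but-3-enyl side chain on C3' (diastereomer mixture) | O=C1CC(CC(O[Si](C)(C)C(C)(C)C)C=C)CCCCCCCCCCCCCCc2cc(OC)c(O1)c(OC)c2 | intermediate
17 | macrolactone with a titanium alkylidene on C6', drawn as the dichloride with TMEDA omitted (not isolated) | O=C1CC(CC(O[Si](C)(C)C(C)(C)C)C=[Ti](Cl)Cl)CCCCCCCCCCCCCCc2cc(OC)c(O1)c(OC)c2 | intermediate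
18 | macrocyclic 1-aryloxy-3-(TBS-oxy)-5-alkylcyclohexene (diastereomer mixture) | CC(C)(C)[Si](C)(C)OC1C=C2CC(C1)CCCCCCCCCCCCCCc1cc(OC)c(O2)c(OC)c1 | intermediate
19 | macrocyclic 3-aryloxy-5-alkylcyclohex-2-en-1-ol (diastereomer mixture) | OC1C=C2CC(C1)CCCCCCCCCCCCCCc1cc(OC)c(O2)c(OC)c1 | intermediate
20 | macrocyclic 3-aryloxy-5-alkylcyclohex-2-en-1-one (racemic) | O=C1C=C2CC(C1)CCCCCCCCCCCCCCc1cc(OC)c(O2)c(OC)c1 | intermediate
21 | macrocyclic 3-aryloxy-5-alkylcyclohexa-2,5-dien-1-one (not isolated) | O=C1C=C2CC(=C1)CCCCCCCCCCCCCCc1cc(OC)c(O2)c(OC)c1 | intermediate
22 | robustol 2'',6''-di-O-methyl ether | Oc1cc2cc(c1)Oc1c(OC)cc(cc1OC)CCCCCCCCCCCCCC2 | intermediate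
23 | robustol | Oc1cc2cc(c1)Oc1c(O)cc(cc1O)CCCCCCCCCCCCCC2 | target

## Step count and least certain steps

Total step count: 13. Longest linear sequence: 10 steps (steps 2, 3, 6, 7, 8, 9, 10, 11, 12, 13). The branches through step 1 and through steps 4 and 5 are equally long.

**Step 9 (key step).**
- **Risk.** The most likely failure is plain ethylidenation of the ester without ring closure. The vinyl group sits next to a bulky silyloxy carbon, so alkylidene exchange there may be slower than attack of the reagent on the activated carbonyl. A second danger is expulsion of the aryloxide from the oxatitanacycle, an acyl-transfer path favoured by the good leaving group, which would cut the macrocycle.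
- **Fallback.** Olefination and ring closure are separated and given to two different metals. Starting from 16, methylenation of the ester with TiCl4/Zn/PbCl2/TMEDA/CH2Br2 (or Cp2TiMe2 in toluene) should give the macrocyclic exocyclic methylene enol ether F1. Enol ether–olefin ring-closing metathesis with the second-generation Grubbs catalyst RuCl2(H2IMes)(PCy3)(=CHPh) in hot toluene should then initiate at the vinyl group, close onto the 1,1-disubstituted enol ether and return to the route at 18.

**Step 8.**
- **Risk.** Intermolecular acylation to dimers and oligomers may compete. Capture of the acylpyridinium ion by the flanked phenol may also be slow, which gives the activated acid time to be diverted, for example by transfer of the aromatic acyl group.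
- **Fallback.** The nucleophile is activated instead of the electrophile. Starting from 14, EDC·HCl and an excess of pentafluorophenol should give the isolable pentafluorophenyl ester F2, because the acidic, unhindered reagent phenol outcompetes the hindered internal one. Slow addition of F2 to Cs2CO3 in MeCN at high dilution should generate the caesium phenoxide, which displaces pentafluorophenoxide and returns to the route at 16.

**Step 12.**
- **Risk.** Acid, the water formed and heat may hydrolyse the vinylogous aryl ester, which would open the macrocycle. Palladation at C2' may also be slow, because a vinylogous ester enolises less readily than a plain enone, and the catalyst may then aggregate to palladium metal.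
- **Fallback.** A stepwise, enolate-based dehydrogenation (Saegusa–Ito) is used. Starting from 20, kinetic α'-deprotonation with LDA and trapping with TMSCl at −78 °C should give the cross-conjugated trimethylsilyl dienol ether F3. Treatment of F3 with Pd(OAc)2 in MeCN should deliver dienone 21 and, after tautomerisation, return to the route at 22.

**Step 10.**
- **Risk.** The C1'–O bond may ionise with assistance from the enol ether oxygen and then hydrolyse, the process used deliberately in the Stork–Danheiser enone transposition. This would release the ring B phenol and cut the macrocycle during work-up or handling.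
- **Fallback.** The free alcohol is avoided altogether. Starting from 18, DDQ in CH2Cl2/pH 7 buffer at 0 °C should abstract hydride from the doubly activated C1' position and, after loss of the silyl group, give the enone directly, returning to the route at 20. This fallback makes no new compound (F0). Competing oxidation at the ring B benzylic position would have to be watched.

**Step 3.**
- **Risk.** Double arylation of the dibromide, homocoupling of the aryl Grignard reagent and sluggish coupling of an electron-rich aryl nucleophile may lower the throughput of the ring B fragment.
- **Fallback.** The chain ends are differentiated before the coupling. Starting from 1, monobromination with 48% aq HBr in refluxing toluene should give 14-bromotetradecan-1-ol F4. Its hydroxyl is converted into the magnesium alkoxide with MeMgCl, and F4 is coupled with 5 under Li2CuCl4 catalysis to give 14-{4-[(tert-butyldimethylsilyl)oxy]-3,5-dimethoxyphenyl}tetradecan-1-ol F5. An Appel reaction (CBr4, PPh3, CH2Cl2) then returns to the route at 6.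

## Further compounds

F1 | step 9 | macrocyclic exocyclic methylene enol ether from methylenation of 16 (diastereomer mixture) | C=C1CC(CC(O[Si](C)(C)C(C)(C)C)C=C)CCCCCCCCCCCCCCc2cc(OC)c(O1)c(OC)c2
F2 | step 8 | pentafluorophenyl ester of acid 14 (diastereomer mixture) | O=C(Oc1c(F)c(F)c(F)c(F)c1F)CC(CC(O[Si](C)(C)C(C)(C)C)C=C)CCCCCCCCCCCCCCc1cc(OC)c(O)c(OC)c1
F3 | step 12 | cross-conjugated trimethylsilyl dienol ether of enone 20 (racemic) | C[Si](C)(C)OC1=CC2CC(=C1)Oc1c(OC)cc(cc1OC)CCCCCCCCCCCCCC2
F4 | step 3 | 14-bromotetradecan-1-ol | OCCCCCCCCCCCCCCBr
F5 | step 3 | 14-{4-[(tert-butyldimethylsilyl)oxy]-3,5-dimethoxyphenyl}tetradecan-1-ol | OCCCCCCCCCCCCCCc1cc(OC)c(O[Si](C)(C)C(C)(C)C)c(OC)c1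
F0 | step 10 | none | none
A1 | alternative 1 | 4-chloro-3-methoxy-2-{3-methoxy-5-[15-(tributylstannyl)hexadec-15-en-1-yl]phenoxy}cyclobut-2-en-1-one (racemic) | O=C1C(Oc2cc(OC)cc(CCCCCCCCCCCCCCC(=C)[Sn](CCCC)(CCCC)CCCC)c2)=C(OC)C1Cl
A2 | alternative 1 | robustol dimethyl ether with the C2'' hydroxyl free (methyl ethers on the C1' and C6'' oxygens) | COc1cc2cc(c1)Oc1c(O)cc(cc1OC)CCCCCCCCCCCCCC2
A3 | alternative 2 | 3-chloro-5-[14-(4-hydroxy-3,5-dimethoxyphenyl)tetradecyl]cyclohex-2-en-1-one (racemic) | O=C1C=C(Cl)CC(C1)CCCCCCCCCCCCCCc1cc(OC)c(O)c(OC)c1
A4 | alternative 2 | macrocyclic 3-aryloxy-5-alkylcyclohex-2-en-1-one (racemic, identical with 20) | O=C1C=C2CC(C1)CCCCCCCCCCCCCCc1cc(OC)c(O2)c(OC)c1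
A5 | alternative 3 | 23-membered benzylic sulfone of tri-O-methylrobustol (SO2 between C1 and C2) | COc1cc2cc(c1)Oc1c(OC)cc(cc1OC)CS(=O)(=O)CCCCCCCCCCCCC2
A6 | alternative 3 | 1,2-didehydro-tri-O-methylrobustol, drawn E | COc1cc2cc(c1)Oc1c(OC)cc(cc1OC)/C=C/CCCCCCCCCCCC2
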